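**Plan**

Guaianolide numbering is used; primed atoms belong to the half that ends with the C3' ketone (unit B), unprimed atoms to the diol half (unit A).
Retrosynthesis: the C3' ketone and the two lactone methylenes are taken back to a C3' carbinol and 11-methyl lactones, then the C3(OH)–C4(OH) bond is cut. This bond is shared by the cyclopentane of unit A (C1–C5) and the central cyclopentane (C3, C4, C15, C15', C4'), so the two five-membered rings are the halves of a cyclooctane-1,5-dione (C3, C2, C1, C5, C4, C15, C15', C4').
The eight-membered ring is then cut at C3–C4' and C15–C15' (De Mayo [2+2]/retro-aldol, run through a silicon tether from O3 to O3'). This gives a ring-expanded unit A ketol and the unit B allylic alcohol, both made from one epoxide derived from α-santonin.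
Forward: hydroazulene and lactone by photorearrangement of α-santonin, common epoxide, divergence into the two halves, tether, cyclobutane, eight-membered diketone, the cyclopentane of unit A and the central cyclopentane together by ketyl coupling, then lactone methylenes and C3' ketone.
Stereochemistry: C1, C6 and C7 of both halves come from α-santonin and its rearrangement, C5 from hydrogenation, C4' from tether-directed cycloaddition on the α-face, C3 and C4 from hydroxyl-chelated ketyl coupling.

Key step: step 14

Assumption: the C3 carbinol centre of 12, 14 and 15 and the cyclobutane centres C3 and C15 of 17 and 18 are transient, so these compounds are carried as epimer mixtures and drawn without configuration at those atoms.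

Step 1
Reactants: 1 α-santonin
Product: 2 isophotosantonic lactone
Conditions: hν (medium-pressure Hg lamp), AcOH–H2O (1:1), reflux
Reagents that add atoms: water, O
Why: Photochemical rearrangement of the cross-conjugated cyclohexadienone (santonin to isophotosantonic lactone type): the excited dienone bonds C1 to C5 and water opens the cyclopropyl cation at C10 on the side away from the breaking C5–C10 bond, which should give H1 and the C10 hydroxyl both α while C6, C7 and C11 stay as in 1.

Step 2
Reactants: 2 isophotosantonic lactone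
Product: 3 4,5-dihydroisophotosantonic lactone
Conditions: H2 (1 atm), Pd/C (10 wt% palladium on carbon), EtOAc, rt
Reagents that add atoms: none
Why: Heterogeneous catalytic hydrogenation of the C4=C5 enone bond; syn delivery of hydrogen to the α-face, away from the β-methyl on C10, is expected to give the cis ring fusion (H5 α) with H4 α.

Step 3
Reactants: 3 4,5-dihydroisophotosantonic lactone
Product: 4 3β,10α-diol
Conditions: NaBH4, MeOH, 0 °C
Reagents that add atoms: none
Why: Hydride reduction of the cyclopentanone from its convex α-face should give the 3β-alcohol, trans to H4 as the coming anti-elimination requires, and leaves the lactone alone.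

Step 4
Reactants: 4 3β,10α-diol
Product: 6 10α-hydroxy-1α,5αH-guai-3-en-6α,12-olide, via 3β-mesylate 5 (not isolated)
Conditions: MsCl, Et3N, CH2Cl2, −10 °C; then DBU, toluene, 100 °C
Reagents that add atoms: none
Why: Chemoselective mesylation of the secondary alcohol and base-induced bimolecular anti-elimination through the anti-periplanar H4 should give the more substituted C3=C4 alkene; the tertiary alcohol is not sulfonylated under these conditions.

Step 5
Reactants: 6 10α-hydroxy-1α,5αH-guai-3-en-6α,12-olide
Product: 7 (11S)-1α,5αH-guaia-3,10(14)-dien-6α,12-olide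
Conditions: SOCl2, pyridine, CH2Cl2, −20 to 0 °C
Reagents that add atoms: none
Why: Dehydration of the tertiary alcohol through its chlorosulfite (pyridine-induced anti-elimination): H1 is syn to the leaving group and cannot be lost, so the methyl hydrogens are expected to give mainly the exocyclic C10=C14 alkene, the Δ9 isomer being removed on AgNO3-impregnated silica.

Step 6
Reactants: 7 (11S)-1α,5αH-guaia-3,10(14)-dien-6α,12-olide
Product: 8 3α,4α-epoxide
Conditions: mCPBA (1.05 equiv), NaHCO3, CH2Cl2, −20 to 0 °C
Reagents that add atoms: mCPBA (3-chloroperoxybenzoic acid), O=C(OO)c1cccc(Cl)c1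
Why: Prilezhaev epoxidation: the trisubstituted C3=C4 alkene is more electron-rich than the 1,1-disubstituted C10=C14 alkene and is attacked on the convex α-face of the cis-fused bicycle, which sets C3 and C4.

Step 7
Reactants: 8 3α,4α-epoxide
Product: 9 3α-hydroxy-1α,5αH-guaia-4(15),10(14)-dien-6α,12-olide (unit B)
Conditions: Al(OiPr)3, toluene, reflux
Reagents that add atoms: none
Why: Aluminium-alkoxide-mediated isomerisation of a trisubstituted epoxide to an allylic alcohol: syn removal of a C15 methyl hydrogen through a six-membered transition state opens the C4–O bond, so the C3–O bond and its α configuration are retained.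

Step 8
Reactants: 8 3α,4α-epoxide
Product: 11 3,4-seco keto aldehyde (unit A), via 3α,4β-diol 10 (not isolated)
Conditions: H5IO6, THF–H2O, 0 °C to rt
Reagents that add atoms: water, O
Why: Acid-catalysed epoxide hydrolysis and periodate glycol cleavage (Malaprade reaction) in one flask break the C3–C4 bond; the alkene and the lactone are inert and C1 and C5 keep their cis relationship.

Step 9
Reactants: 11 3,4-seco keto aldehyde (unit A)
Product: 12 unit A ketol (six-membered ring C1–C2–C3–C15–C4–C5)
Conditions: L-proline (30 mol%), DMSO, rt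
Reagents that add atoms: none
Why: Amine-catalysed intramolecular aldol addition (6-enolendo, Hajos–Parrish type): the enamine of the methyl ketone attacks the C3 aldehyde through C15, the only ring size available, and the mild conditions should stop at the ketol; the new C3 carbinol centre is transient and both epimers are used.

Step 10
Reactants: 9 3α-hydroxy-1α,5αH-guaia-4(15),10(14)-dien-6α,12-olide (unit B); 12 unit A ketol
Product: 14 diisopropylsilylene-bridged silaketal, via chlorosilyl ether 13 (not isolated)
Conditions: 9, iPr2SiCl2 (3 equiv), imidazole, CH2Cl2, 0 °C; excess silane evaporated; then 12, imidazole, DMF, rt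
Reagents that add atoms: dichlorodiisopropylsilane, CC(C)[Si](Cl)(Cl)C(C)C
Why: Stepwise formation of an unsymmetrical dialkoxysilane (temporary silicon tether): the hindered dichlorosilane reacts once with 9 and the resulting chlorosilane then silylates the ketol hydroxyl; no stereocentre is touched.

Step 11
Reactants: 14 diisopropylsilylene-bridged silaketal
Product: 16 3-silyloxy enone (C3(OSi)=C15–C4=O), via trimethylsilyl enol ether 15 (not isolated)
Conditions: LiN(iPr)2 (LDA, 1.1 equiv), Me3SiCl, THF, −78 °C; then Pd(OAc)2 (1.1 equiv), MeCN, rt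
Reagents that add atoms: none
Why: Kinetic enolisation at the C15 methylene followed by Saegusa–Ito dehydrogenation: palladium diacetate removes the C3 hydrogen by β-hydride elimination, which gives the vinylogous silyl ester with the oxygen fixed on C3 and erases the transient C3 centre.

Step 12
Reactants: 16 3-silyloxy enone
Product: 17 tethered cyclobutane photoadduct
Conditions: hν (λ > 300 nm, Pyrex), MeCN (2 mM, degassed), 0 °C
Reagents that add atoms: none
Why: Proposed new method: an intramolecular De Mayo-type [2+2] photocycloaddition in which the enol oxygen of a cyclic 1,3-dione is linked to the allylic oxygen of the alkene through a diisopropylsilylene bridge; the triplet of the vinylogous silyl ester should bond C3 to C4' by closing a six-membered C3–O–Si–O–C3'–C4' ring and C15 to C15' (the head-to-tail connectivity that untethered enol derivatives of 1,3-diones also show with 1,1-disubstituted alkenes), the tether from the α-oxygen on C3' brings C3 to the α-face of the alkene and so sets C4', only C4'=C15' is within its reach, which should spare the C10 and C10' methylenes, the C3 and C15 centres of the cyclobutane are lost in the next step, and the closest known reaction types are the De Mayo reaction of 3-acyloxy and 3-silyloxy cycloalkenones and enone–alkene photocycloadditions through temporary silicon tethers.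

Step 13
Reactants: 17 tethered cyclobutane photoadduct
Product: 19 eight-membered 3,4-seco 1,5-diketone, via cyclobutanol 18 (not isolated)
Conditions: HF·pyridine, pyridine, THF, 0 °C to rt
Reagents that add atoms: none
Why: Fluoride cleavage of both Si–O bonds frees the C3 cyclobutanol, which undergoes the strain-driven retro-aldol fragmentation of the De Mayo reaction (C3–C15 cleavage) to the cyclooctane-1,5-dione; C4' is untouched and the buffered medium avoids retro-aldol at C3'.

Step 14
Reactants: 19 eight-membered 3,4-seco 1,5-diketone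
Product: 20 triol (11,13,11',13'-tetrahydro-3'-deoxo-3'α-hydroxyainsliadimer A)
Conditions: SmI2 (3 equiv), THF, −78 °C to rt; aq. NaHCO3
Reagents that add atoms: none
Why: SmI2 (samarium diiodide, divalent samarium) gives one electron to each of the C3 and C4 carbonyl groups, and the two ketyls, held 1,5 across the eight-membered ring, combine to a samarium diolate that is protonated on work-up. The closest known reaction is the SmI2-mediated intramolecular pinacol coupling of 1,5-diketones, in its transannular form on cyclooctane-1,5-diones. The one new bond C3–C4 closes the cyclopentane of unit A (C1–C5) and the central cyclopentane (C3, C4, C15, C15', C4') together, each as a 5-exo-trig attack of a ketyl carbon on the facing carbonyl carbon. C3 is set by chelation of trivalent samarium between the C3 ketyl oxygen and the cis C3' hydroxyl, which holds O3 syn to C3', and C4 must follow because a bicyclo[3.3.0]octane can only be cis-fused; both oxygens then lie on the α-face, syn to H1 and H5, where the solvated diolate also avoids the cycloheptane of unit A (C6, C10). The step needs chemoselectivity for the two ketones and this facial selectivity: the saturated lactones are not reduced, no α-heteroatom ketone is present, a ketyl could reach the C10 or C10' methylene only through 4-exo or 5-endo closures or across a trans-disposed ring, and the absence of base keeps the C3' aldol unit intact.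

Step 15
Reactants: 20 triol
Product: 21 11,11'-bis(phenylseleno) lactone
Conditions: LiN(iPr)2 (LDA, 6 equiv), THF–HMPA, −78 °C; then PhSeSePh, −78 to −20 °C
Reagents that add atoms: diphenyl diselenide, c1ccc(cc1)[Se][Se]c1ccccc1
Why: α-Selenenylation of the two lactone lithium enolates, the three hydroxyls being held as alkoxides by the excess base; the diselenide does not add to the alkenes, and selenium is expected to enter trans to H7 and H7' on each trans-fused lactone.

Step 16
Reactants: 21 11,11'-bis(phenylseleno) lactone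
Product: 23 3'α-hydroxy-3'-deoxoainsliadimer A, via bis-selenoxide 22 (not isolated)
Conditions: H2O2 (30% aq.), pyridine, CH2Cl2, 0 °C to rt
Reagents that add atoms: none
Why: Oxidation to the selenoxides and selenoxide syn-elimination: with selenium trans to H7 only the methyl hydrogens are syn, so both exocyclic α-methylene lactones should form.

Step 17
Reactants: 23 3'α-hydroxy-3'-deoxoainsliadimer A
Product: 24 ainsliadimer A
Conditions: Dess–Martin periodinane, NaHCO3, CH2Cl2, 0 °C to rt
Reagents that add atoms: none
Why: Dess–Martin oxidation of the only secondary alcohol; the tertiary diol has no carbinol hydrogen, and the buffered non-basic medium should spare the resulting β-hydroxy ketone from retro-aldol cleavage.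

**Compound list**

1 | α-santonin | C[C@H]1[C@@H]2CC[C@]3(C=CC(=O)C(=C3[C@H]2OC1=O)C)C | starting material
2 | isophotosantonic lactone (10α-hydroxy-3-oxo-1αH-guai-4-en-6α,12-olide, 11α-methyl) | C[C@H]1[C@@H]2CC[C@@](C)(O)[C@@H]3CC(=O)C(C)=C3[C@H]2OC1=O | intermediate
3 | 4,5-dihydroisophotosantonic lactone (1α,4α,5α-H, cis-fused ketone) | C[C@H]1[C@@H]2CC[C@@](C)(O)[C@@H]3CC(=O)[C@H](C)[C@@H]3[C@H]2OC1=O | intermediate
4 | 3β,10α-diol of 3 | C[C@H]1[C@@H]2CC[C@@](C)(O)[C@@H]3C[C@H](O)[C@H](C)[C@@H]3[C@H]2OC1=O | intermediate
5 | 3β-mesylate of 4 (not isolated) | C[C@H]1[C@@H]2CC[C@@](C)(O)[C@@H]3C[C@H](OS(C)(=O)=O)[C@H](C)[C@@H]3[C@H]2OC1=O | intermediate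
6 | 10α-hydroxy-1α,5αH-guai-3-en-6α,12-olide | C[C@H]1[C@@H]2CC[C@@](C)(O)[C@@H]3CC=C(C)[C@@H]3[C@H]2OC1=O | intermediate
7 | (11S)-1α,5αH-guaia-3,10(14)-dien-6α,12-olide | C[C@H]1[C@@H]2CCC(=C)[C@@H]3CC=C(C)[C@@H]3[C@H]2OC1=O | intermediate
8 | 3α,4α-epoxy-1α,5αH-guai-10(14)-en-6α,12-olide | C[C@H]1[C@@H]2CCC(=C)[C@@H]3C[C@H]4O[C@@]4(C)[C@@H]3[C@H]2OC1=O | intermediate
9 | 3α-hydroxy-1α,5αH-guaia-4(15),10(14)-dien-6α,12-olide (unit B) | C[C@H]1[C@@H]2CCC(=C)[C@@H]3C[C@@H](O)C(=C)[C@@H]3[C@H]2OC1=O | intermediate
10 | 3α,4β-dihydroxy-1α,5αH-guai-10(14)-en-6α,12-olide (not isolated) | C[C@H]1[C@@H]2CCC(=C)[C@@H]3C[C@@H](O)[C@](C)(O)[C@@H]3[C@H]2OC1=O | intermediate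
11 | 3,4-seco keto aldehyde (C1 carries CH2CHO, C5 carries acetyl, cis; unit A) | C[C@H]1[C@@H]2CCC(=C)[C@H](CC=O)[C@H](C(C)=O)[C@H]2OC1=O | intermediate
12 | unit A ketol (cis-fused cyclohexanone C1–C2–C3–C15–C4–C5 with C3 hydroxyl and C4 ketone; C3 epimers) | C[C@H]1[C@@H]2CCC(=C)[C@@H]3CC(O)CC(=O)[C@@H]3[C@H]2OC1=O | intermediate
13 | chlorodiisopropylsilyl ether of 9 (not isolated) | C[C@H]1[C@@H]2CCC(=C)[C@@H]3C[C@@H](O[Si](Cl)(C(C)C)C(C)C)C(=C)[C@@H]3[C@H]2OC1=O | intermediate
14 | silaketal O3'–Si(iPr)2–O3 joining 9 and 12 (C3 epimers) | C[C@H]1[C@@H]2CCC(=C)[C@@H]3C[C@@H](O[Si](C(C)C)(C(C)C)OC4CC(=O)[C@@H]5[C@H]6OC(=O)[C@@H](C)[C@@H]6CCC(=C)[C@@H]5C4)C(=C)[C@@H]3[C@H]2OC1=O | intermediate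
15 | C4 trimethylsilyl enol ether of 14 (not isolated) | C[C@H]1[C@@H]2CCC(=C)[C@@H]3C[C@@H](O[Si](C(C)C)(C(C)C)OC4C=C(O[Si](C)(C)C)[C@@H]5[C@H]6OC(=O)[C@@H](C)[C@@H]6CCC(=C)[C@@H]5C4)C(=C)[C@@H]3[C@H]2OC1=O | intermediate
16 | 3-silyloxy enone (C3(OSi)=C15–C4=O, tethered to O3' of unit B) | C[C@H]1[C@@H]2CCC(=C)[C@@H]3C[C@@H](O[Si](C(C)C)(C(C)C)OC4=CC(=O)[C@@H]5[C@H]6OC(=O)[C@@H](C)[C@@H]6CCC(=C)[C@@H]5C4)C(=C)[C@@H]3[C@H]2OC1=O | intermediate
17 | tethered cyclobutane photoadduct (cyclobutane C3–C15–C15'–C4', C3 on the α-face of C4'; C3 and C15 epimers) | C[C@H]1[C@@H]2CCC(=C)[C@@H]3C[C@H]4O[Si](C(C)C)(C(C)C)OC5(C[C@H]6C(=C)CC[C@H]7[C@H](C)C(=O)O[C@@H]7[C@H]6C(=O)C5C8)[C@@]48[C@@H]3[C@H]2OC1=O | intermediate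
18 | cyclobutanol (C3 and C3' hydroxyls free; not isolated) | C[C@H]1[C@@H]2CCC(=C)[C@@H]3C[C@@H](O)[C@]4(CC5C(=O)[C@@H]6[C@H]7OC(=O)[C@@H](C)[C@@H]7CCC(=C)[C@@H]6CC45O)[C@@H]3[C@H]2OC1=O | intermediate
19 | eight-membered 3,4-seco 1,5-diketone (ring C3, C2, C1, C5, C4, C15, C15', C4'; C3 and C4 ketones, 3'α-hydroxyl, 11-methyl lactones) | C[C@H]1[C@@H]2CCC(=C)[C@@H]3C[C@@H](O)[C@]4(CCC(=O)[C@@H]5[C@H]6OC(=O)[C@@H](C)[C@@H]6CCC(=C)[C@@H]5CC4=O)[C@@H]3[C@H]2OC1=O | intermediate
20 | triol, 11,13,11',13'-tetrahydro-3'-deoxo-3'α-hydroxyainsliadimer A (3α,4α-diol) | C[C@@H]1C(=O)O[C@@H]2[C@@H]3[C@@H](C[C@@]4(O)[C@]3(O)CC[C@]43[C@H](O)C[C@H]4C(=C)CC[C@H]5[C@H](C)C(=O)O[C@@H]5[C@H]43)C(=C)CC[C@@H]12 | intermediate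
21 | 11,11'-bis(phenylseleno) derivative of 20 (selenium β, trans to H7 and H7') | C[C@]1([Se]c6ccccc6)C(=O)O[C@@H]2[C@@H]3[C@@H](C[C@@]4(O)[C@]3(O)CC[C@]43[C@H](O)C[C@H]4C(=C)CC[C@H]5[C@@](C)([Se]c6ccccc6)C(=O)O[C@@H]5[C@H]43)C(=C)CC[C@@H]12 | intermediate
22 | bis-selenoxide of 21 (not isolated) | C[C@]1([Se](=O)c6ccccc6)C(=O)O[C@@H]2[C@@H]3[C@@H](C[C@@]4(O)[C@]3(O)CC[C@]43[C@H](O)C[C@H]4C(=C)CC[C@H]5[C@@](C)([Se](=O)c6ccccc6)C(=O)O[C@@H]5[C@H]43)C(=C)CC[C@@H]12 | intermediate
23 | 3'α-hydroxy-3'-deoxoainsliadimer A | C=C1C(=O)O[C@@H]2[C@@H]3[C@@H](C[C@@]4(O)[C@]3(O)CC[C@]43[C@H](O)C[C@H]4C(=C)CC[C@H]5C(=C)C(=O)O[C@@H]5[C@H]43)C(=C)CC[C@@H]12 | intermediate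
24 | ainsliadimer A | C=C1C(=O)O[C@@H]2[C@@H]3[C@@H](C[C@@]4(O)[C@]3(O)CC[C@]43C(=O)C[C@H]4C(=C)CC[C@H]5C(=C)C(=O)O[C@@H]5[C@H]43)C(=C)CC[C@@H]12 | target

**Step count**

Total: 17 steps. Longest linear sequence: 16 steps (steps 1–6 and 8–17, from α-santonin through unit A).

**Steps most likely to fail**

Step 12. The tethered triplet enone may not find a productive geometry: closure of the six-membered O–Si–O ring may be slow, a crossed addition may compete, or the enone may add in a carvone-type internal [2+2] to the C10=C14 alkene of unit A. The fallback is the classical untethered De Mayo reaction. It sets out from ketol 12, which is oxidised with Dess–Martin periodinane to the unit A cyclohexane-1,3-dione F1. The enol of F1 is irradiated (Pyrex, MeCN) with a fivefold excess of allylic alcohol 9; the cyclobutanol 18 fragments in the flask and the route is rejoined at diketone 19. Facial control then rests on the convex α-face of 9 alone. Adducts of the other enol tautomer and of the C10'=C14' alkene would have to be separated, and unreacted 9 is recovered.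

Step 14. The ketyl–ketyl union may show poor facial selectivity (cis-diol on the β-face), or proton transfer from the C3' hydroxyl may lead to simple reduction of the C3 ketone. The fallback replaces reductive coupling by deoxygenative coupling and directed dihydroxylation. It sets out from diketone 19: McMurry coupling (TiCl3(DME)1.5, Zn–Cu, DME, reflux) gives the tetrasubstituted C3=C4 alkene F2. Stoichiometric OsO4·TMEDA (CH2Cl2, −78 °C) is then delivered by hydrogen bonding to the C3' hydroxyl onto the alkene face syn to C3' and gives the cyclic osmate ester F3 (hexavalent osmium). Cleavage with aqueous Na2SO3 rejoins the route at triol 20.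

Step 15. Twofold lactone enolisation on a trilithium alkoxide may be incomplete or unselective, leaving mono-selenide or starting material. The fallback uses soft enolisation instead of lithium enolates. It sets out from triol 20: Me3SiOTf and Et3N (CH2Cl2, 0 °C) silylate the three hydroxyls and convert both lactones into ketene silyl acetals, giving the pentakis(trimethylsilyl) compound F4. N-(Phenylseleno)phthalimide then selenenylates both ketene acetals without touching the alkenes and gives the tris(trimethylsilyl) ether F5 of the bis-selenide. Dilute HCl in MeOH removes the silyl ethers and rejoins the route at 21.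

**Further compounds**

F1 | step 12 | unit A cyclohexane-1,3-dione (C3 and C4 ketones) | C[C@H]1[C@@H]2CCC(=C)[C@@H]3CC(=O)CC(=O)[C@@H]3[C@H]2OC1=O
F2 | step 14 | C3=C4 alkene (bicyclo[3.3.0]oct-1(5)-ene core, 3'α-hydroxyl) | C[C@@H]1C(=O)O[C@@H]2[C@@H]3[C@@H](CC4=C3CC[C@]43[C@H](O)C[C@H]4C(=C)CC[C@H]5[C@H](C)C(=O)O[C@@H]5[C@H]43)C(=C)CC[C@@H]12
F3 | step 14 | cyclic 3,4-osmate ester of 20, TMEDA complex (hexavalent osmium) | C[C@@H]1C(=O)O[C@@H]2[C@@H]3[C@@H](C[C@@]4(O7)[C@]3(O[Os]7(=O)=O)CC[C@]43[C@H](O)C[C@H]4C(=C)CC[C@H]5[C@H](C)C(=O)O[C@@H]5[C@H]43)C(=C)CC[C@@H]12.CN(C)CCN(C)C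
F4 | step 15 | bis(ketene trimethylsilyl acetal) tris(trimethylsilyl ether) of 20 | CC1=C(O[Si](C)(C)C)O[C@@H]2[C@@H]3[C@@H](C[C@@]4(O[Si](C)(C)C)[C@]3(O[Si](C)(C)C)CC[C@]43[C@H](O[Si](C)(C)C)C[C@H]4C(=C)CC[C@H]5C(C)=C(O[Si](C)(C)C)O[C@@H]5[C@H]43)C(=C)CC[C@@H]12
F5 | step 15 | tris(trimethylsilyl) ether of bis-selenide 21 | C[C@]1([Se]c6ccccc6)C(=O)O[C@@H]2[C@@H]3[C@@H](C[C@@]4(O[Si](C)(C)C)[C@]3(O[Si](C)(C)C)CC[C@]43[C@H](O[Si](C)(C)C)C[C@H]4C(=C)CC[C@H]5[C@@](C)([Se]c6ccccc6)C(=O)O[C@@H]5[C@H]43)C(=C)CC[C@@H]12
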